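**Strategy**

- Cuts: the aryl ketone is traced back to a 3-substituted 4,7-dihydroxycoumarin (ketone C=O is coumarin C4, the α-CH2 is C3, C2 is given back as CO2, the ortho phenol oxygen is O1). Next the bond from coumarin C3 to the quaternary carbon is cut, then the furan C2–CH2 bond, then the C8–O bond of an oxidised geranyl acetate.
- Enabling feature: the 2,4-dihydroxyphenyl ketone whose α-CH2 sits on the quaternary carbon (methyl, vinyl, chain) is what is left of a pyranone ring after lactone opening and loss of C2. That CH2 is therefore the acidic C3 between C2 and C4 of a purchasable cyclic 1,3-dicarbonyl, and the vinyl-bearing quaternary carbon is the substituted terminus of a geranyl-type allyl unit.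
- Forward order: geranyl acetate is oxidised at its E-methyl group, brominated and coupled at that carbon with borylated 3-methylfuran; the acetate is exchanged for a methyl carbonate; the 7-O-silylated coumarin is allylated at C3 with allylic transposition; alkali then opens the pyranone and C2 leaves as CO2. No ring is built: the benzene and furan rings are bought, and the bought pyranone ring is destroyed.
- Stereochemistry: the single stereocentre (R in the target, S at the coumarin stage, same spatial arrangement) is set by the chiral complex made from [Ir(cod)Cl]2 and a BINOL phosphoramidite reading the E C2–C3 alkene of the carbonate. The 6E alkene comes from geranyl acetate through E-selective SeO2 oxidation and is not touched again.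

Key step: step 8

Remark on the chemistry: the sense of induction for this untested nucleophile–electrophile pair cannot be fixed beforehand, so the phosphoramidite antipode that delivers 3S in 12 is used (both antipodes are available); 4,7-dihydroxycoumarin is taken as a commercial starting material.

**Route**

Step 1
Reactants: 1 geranyl acetate [(2E)-3,7-dimethylocta-2,6-dien-1-yl acetate]
Product: 2 (2E,6E)-8-hydroxy-3,7-dimethylocta-2,6-dien-1-yl acetate
Conditions: SeO2 (0.3 equiv), t-BuOOH (3 equiv), salicylic acid (0.1 equiv), CH2Cl2, 0 °C to rt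
Reagents that add atoms: tert-butyl hydroperoxide, CC(C)(C)OO (terminal oxygen source); selenium dioxide, O=[Se]=O (catalytic oxygen carrier)
Why: Riley allylic oxidation (ene reaction, then [2,3]-sigmatropic shift) of the more electron-rich 6,7-alkene should hydroxylate the methyl group trans to the chain, so the new trisubstituted alkene is E and the acetate-deactivated 2,3-alkene is left alone.

Step 2
Reactants: 2 (2E,6E)-8-hydroxy-3,7-dimethylocta-2,6-dien-1-yl acetate
Product: 3 (2E,6E)-8-bromo-3,7-dimethylocta-2,6-dien-1-yl acetate
Conditions: CBr4 (1.2 equiv), PPh3 (1.25 equiv), CH2Cl2, 0 °C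
Reagents that add atoms: carbon tetrabromide, BrC(Br)(Br)Br
Why: Appel bromination displaces the oxyphosphonium group at the unhindered primary allylic carbon under neutral conditions, so neither the alkene geometry nor the acetate should be affected.

Step 3
Reactants: 4 3-methylfuran
Product: 5 4,4,5,5-tetramethyl-2-(4-methylfuran-2-yl)-1,3,2-dioxaborolane
Conditions: [Ir(OMe)(cod)]2 (1 mol %), 4,4'-di-tert-butyl-2,2'-bipyridine (2 mol %), B2pin2 (0.4 equiv, furan in excess), hexane, rt; short-path distillation
Reagents that add atoms: bis(pinacolato)diboron, CC1(C)OB(OC1(C)C)B1OC(C)(C)C(C)(C)O1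
Why: iridium-catalysed aromatic C–H borylation is sterically governed and favours the furan α-position, so the boryl group should enter at C5, away from the methyl group, with excess furan suppressing double borylation.

Step 4
Reactants: 3 (2E,6E)-8-bromo-3,7-dimethylocta-2,6-dien-1-yl acetate; 5 4,4,5,5-tetramethyl-2-(4-methylfuran-2-yl)-1,3,2-dioxaborolane
Product: 6 (2E,6E)-3,7-dimethyl-8-(4-methylfuran-2-yl)octa-2,6-dien-1-yl acetate
Conditions: Pd(PPh3)4 (5 mol %), K2CO3 (2 equiv), THF/H2O (10:1), degassed, rt to 40 °C
Reagents that add atoms: none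
Why: in this Suzuki–Miyaura allyl–aryl coupling, zerovalent palladium should ionise the primary allylic bromide much faster than the trisubstituted allylic acetate and deliver the furyl group to the unsubstituted allyl terminus, which keeps the E alkene.

Step 5
Reactants: 6 (2E,6E)-3,7-dimethyl-8-(4-methylfuran-2-yl)octa-2,6-dien-1-yl acetate
Product: 7 (2E,6E)-3,7-dimethyl-8-(4-methylfuran-2-yl)octa-2,6-dien-1-ol
Conditions: K2CO3 (0.2 equiv), MeOH, rt
Reagents that add atoms: none
Why: base-catalysed transesterification (Zemplén-type methanolysis) should remove the acetate as methyl acetate without touching the furan or the alkenes.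

Step 6
Reactants: 7 (2E,6E)-3,7-dimethyl-8-(4-methylfuran-2-yl)octa-2,6-dien-1-ol
Product: 8 methyl (2E,6E)-3,7-dimethyl-8-(4-methylfuran-2-yl)octa-2,6-dien-1-yl carbonate
Conditions: ClCO2Me (1.5 equiv), pyridine (3 equiv), CH2Cl2, 0 °C; chromatography on AgNO3-impregnated silica gel if any 2Z isomer is present
Reagents that add atoms: methyl chloroformate, COC(=O)Cl
Why: O-acylation of the primary allylic alcohol with a chloroformate in a pyridine-buffered medium should give the carbonate, the leaving group that later supplies the methoxide base, without harming the furan.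

Step 7
Reactants: 9 4,7-dihydroxycoumarin
Product: 11 4-hydroxy-7-(triisopropylsilyloxy)coumarin, via bis-silyl ether 10 (not isolated)
Conditions: i-Pr3SiCl (2.3 equiv), imidazole (5 equiv), DMF, 0 °C to rt; then THF/H2O/AcOH (4:1:1), rt
Reagents that add atoms: triisopropylsilyl chloride, CC(C)[Si](Cl)(C(C)C)C(C)C
Why: silyl ether formation with a silyl chloride and imidazole caps both hydroxyl groups, and the silyl group on O4, part of a vinylogous silyl ester, should be hydrolysed by dilute acetic acid while the hindered aryl silyl ether at O7 stays.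

Step 8
Reactants: 8 methyl (2E,6E)-3,7-dimethyl-8-(4-methylfuran-2-yl)octa-2,6-dien-1-yl carbonate; 11 4-hydroxy-7-(triisopropylsilyloxy)coumarin
Product: 12 3-[(3S,6E)-3,7-dimethyl-8-(4-methylfuran-2-yl)octa-1,6-dien-3-yl]-4-hydroxy-7-(triisopropylsilyloxy)coumarin
Conditions: [Ir(cod)Cl]2 (2 mol %), O,O'-(1,1'-binaphthalene-2,2'-diyl) N,N-bis(1-phenylethyl)phosphoramidite (single antipode, 4 mol %), preactivated with n-PrNH2 (THF, 50 °C, volatiles then removed); 11 (1.1 equiv), THF, 50 °C, no added base; pH 7 phosphate work-up
Reagents that add atoms: none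
Why: Proposed new method: the cyclometalated phosphoramidite complex of monovalent iridium formed from [Ir(cod)Cl]2 ionises the E-carbonate 8 with loss of CO2 and methoxide to an allyl complex of trivalent iridium that holds the chain syn and the methyl group anti on one terminus; the methoxide, the only base present, deprotonates the vinylogous acid 11, and the soft C3 enolate attacks that disubstituted terminus from the face opposite the metal, which transposes the alkene into the vinyl group. The closest known reaction types are the branched alkylation of malonates by E-trisubstituted allylic carbonates under the same catalyst class, which gives acyclic all-carbon quaternary centres, and the C3-allylation of 4-hydroxycoumarins by monosubstituted allyl electrophiles; the pairing of a coumarin enolate with a trisubstituted allyl unit is the untested part. No ring closes: a single C–C bond joins coumarin C3 to chain C3. The new quaternary stereocentre is controlled by the ligand antipode, which decides the allyl face bound to iridium, read against the fixed E geometry of the C2–C3 alkene of 8. The step needs branched over linear attack, C- over O-alkylation and one allyl face: the preference of this catalyst class for the more substituted terminus should give the first, re-ionisation of any 4-O-allyl enol ether (an allylic ester of a good leaving group) returns it to the C-alkylation path, and isomerically pure 8 with allyl isomerisation slower than attack should give the third.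

Step 9
Reactants: 12 3-[(3S,6E)-3,7-dimethyl-8-(4-methylfuran-2-yl)octa-1,6-dien-3-yl]-4-hydroxy-7-(triisopropylsilyloxy)coumarin
Product: 15 (3R,6E)-1-(2,4-dihydroxyphenyl)-3-ethenyl-3,7-dimethyl-8-(4-methylfuran-2-yl)oct-6-en-1-one, via desilylated coumarin 13 (not isolated), via keto acid 14 (not isolated)
Conditions: NaOH (2 M aq., 8 equiv), EtOH, 85 °C, argon; then AcOH to pH 4–5, 40 °C
Reagents that add atoms: none
Why: hydroxide should first saponify the aryl silyl ether and then open the pyranone at C2 (classical alkaline ketonic cleavage of a 3-alkyl-4-hydroxycoumarin), and the β-keto acid freed on weakly acidic work-up decarboxylates to the aryl ketone without change at the quaternary stereocentre, which carries no hydrogen.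

**Compound list**

1 | geranyl acetate | CC(C)=CCC/C(C)=C/COC(C)=O | starting material
2 | (2E,6E)-8-hydroxy-3,7-dimethylocta-2,6-dien-1-yl acetate | OC/C(C)=C/CC/C(C)=C/COC(C)=O | intermediate
3 | (2E,6E)-8-bromo-3,7-dimethylocta-2,6-dien-1-yl acetate | BrC/C(C)=C/CC/C(C)=C/COC(C)=O | intermediate
4 | 3-methylfuran | Cc1ccoc1 | starting material
5 | 4,4,5,5-tetramethyl-2-(4-methylfuran-2-yl)-1,3,2-dioxaborolane | Cc1coc(B2OC(C)(C)C(C)(C)O2)c1 | intermediate
6 | (2E,6E)-3,7-dimethyl-8-(4-methylfuran-2-yl)octa-2,6-dien-1-yl acetate | Cc1coc(C/C(C)=C/CC/C(C)=C/COC(C)=O)c1 | intermediate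
7 | (2E,6E)-3,7-dimethyl-8-(4-methylfuran-2-yl)octa-2,6-dien-1-ol | Cc1coc(C/C(C)=C/CC/C(C)=C/CO)c1 | intermediate
8 | methyl (2E,6E)-3,7-dimethyl-8-(4-methylfuran-2-yl)octa-2,6-dien-1-yl carbonate | Cc1coc(C/C(C)=C/CC/C(C)=C/COC(=O)OC)c1 | intermediate
9 | 4,7-dihydroxycoumarin | O=c1cc(O)c2ccc(O)cc2o1 | starting material
10 | 4,7-bis(triisopropylsilyloxy)coumarin | O=c1cc(O[Si](C(C)C)(C(C)C)C(C)C)c2ccc(O[Si](C(C)C)(C(C)C)C(C)C)cc2o1 | intermediate
11 | 4-hydroxy-7-(triisopropylsilyloxy)coumarin | O=c1cc(O)c2ccc(O[Si](C(C)C)(C(C)C)C(C)C)cc2o1 | intermediate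
12 | 3-[(3S,6E)-3,7-dimethyl-8-(4-methylfuran-2-yl)octa-1,6-dien-3-yl]-4-hydroxy-7-(triisopropylsilyloxy)coumarin | C=C[C@](C)(CC/C=C(\C)Cc1cc(C)co1)c1c(O)c2ccc(O[Si](C(C)C)(C(C)C)C(C)C)cc2oc1=O | intermediate
13 | 3-[(3S,6E)-3,7-dimethyl-8-(4-methylfuran-2-yl)octa-1,6-dien-3-yl]-4,7-dihydroxycoumarin | C=C[C@](C)(CC/C=C(\C)Cc1cc(C)co1)c1c(O)c2ccc(O)cc2oc1=O | intermediate
14 | (3S,6E)-2-(2,4-dihydroxybenzoyl)-3-ethenyl-3,7-dimethyl-8-(4-methylfuran-2-yl)oct-6-enoic acid (both C2 epimers, present as its sodium salt) | C=C[C@](C)(CC/C=C(\C)Cc1cc(C)co1)C(C(=O)O)C(=O)c1ccc(O)cc1O | intermediate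
15 | (3R,6E)-1-(2,4-dihydroxyphenyl)-3-ethenyl-3,7-dimethyl-8-(4-methylfuran-2-yl)oct-6-en-1-one (CNP0249327.1) | C=C[C@](C)(CC/C=C(\C)Cc1cc(C)co1)CC(=O)c1ccc(O)cc1O | target

**Count**

Total: 9 steps. Longest linear sequence: 7 steps (steps 1, 2, 4, 5, 6, 8 and 9, from geranyl acetate).

**Steps most likely to fail**

Step 8 (the new method). What may go wrong: the hindered, weakly basic coumarin enolate attacks the unsubstituted allyl terminus or reacts at oxygen without being funnelled back; the acidic pronucleophile protonates the metallacycle and stops turnover; or the allyl complex equilibrates between its faces before attack and enantiomeric purity falls. The fallback uses known chemistry, sets out from alcohol 7 and coumarin 11, and comes back at 12. Mitsunobu etherification (PPh3, diisopropyl azodicarboxylate, THF, 0 °C) should join O4 of 11 to C1 of 7 as 4-{[(2E,6E)-3,7-dimethyl-8-(4-methylfuran-2-yl)octa-2,6-dien-1-yl]oxy}-7-(triisopropylsilyloxy)coumarin F1. Heating in toluene (about 110 °C) should bring about the Claisen [3,3] rearrangement that moves the allyl group from oxygen to C3 with transposition (an isomeric 2-O-allyl chromone would reach the same carbon), giving rac-3-[(6E)-3,7-dimethyl-8-(4-methylfuran-2-yl)octa-1,6-dien-3-yl]-4-hydroxy-7-(triisopropylsilyloxy)coumarin F2. The enantiomers would be separated by preparative chromatography on a chiral stationary phase (the acidic 4-hydroxyl also allows a classical salt resolution with a cinchona base); the S enantiomer is 12. The cost is half of the material.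

Step 9. What may go wrong: hydroxide addition to the lactone carbonyl, flanked by the quaternary carbon and deactivated in the coumarin anion, is too slow at a temperature the skipped furyl alkene tolerates; harsher alkali moves that alkene into conjugation with the furan or cleaves the keto acid by retro-Claisen fragmentation instead of decarboxylation. The fallback avoids the lactone, sets out from carbonate 8, and comes back at 15. The known branched alkylation of dimethyl malonate by E-trisubstituted allylic carbonates ([Ir(cod)Cl]2, the phosphoramidite antipode giving 3S, ZnI2, NaN(SiMe3)2, THF) should give dimethyl 2-[(3S,6E)-3,7-dimethyl-8-(4-methylfuran-2-yl)octa-1,6-dien-3-yl]propanedioate F3. Krapcho dealkoxycarbonylation (LiCl, wet DMSO, 150 °C) gives methyl (3R,6E)-3-ethenyl-3,7-dimethyl-8-(4-methylfuran-2-yl)oct-6-enoate F4. MeNH(OMe)·HCl and i-PrMgCl (THF, −20 °C) give the Weinreb amide (3R,6E)-3-ethenyl-N-methoxy-N,3,7-trimethyl-8-(4-methylfuran-2-yl)oct-6-enamide F5. Separately, 4-bromoresorcinol is silylated (t-BuMe2SiCl, imidazole, DMF) to 1-bromo-2,4-bis(tert-butyldimethylsilyloxy)benzene F6 and converted with Mg in THF into [2,4-bis(tert-butyldimethylsilyloxy)phenyl]magnesium bromide F7. This adds once to F5 (Weinreb ketone synthesis) to give (3R,6E)-1-[2,4-bis(tert-butyldimethylsilyloxy)phenyl]-3-ethenyl-3,7-dimethyl-8-(4-methylfuran-2-yl)oct-6-en-1-one F8. Bu4NF buffered with acetic acid (THF, 0 °C) removes both silyl groups and gives 15.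

Step 4. What may go wrong: protodeboronation of the 2-furyl boronate in the aqueous base outruns transmetalation, and a slow coupling gives zerovalent palladium time to ionise the allylic acetate or to scramble the allyl terminus and the alkene geometry. The fallback is a base-free Negishi coupling that sets out from 3-methylfuran 4 and bromide 3 and comes back at 6. Deprotonation of 4 at the unhindered α-position with lithium 2,2,6,6-tetramethylpiperidide (THF, −78 °C) should give (4-methylfuran-2-yl)lithium F9. ZnCl2 converts it into chlorido(4-methylfuran-2-yl)zinc F10, and Pd(PPh3)4 (THF, 0 °C) couples this with 3. The organozinc leaves the acetate alone and no water is present; a 2,3-disubstituted furan from deprotonation next to the methyl group would be removed by chromatography at 6 or 7.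

**Further compounds**

F1 | step 8 | 4-{[(2E,6E)-3,7-dimethyl-8-(4-methylfuran-2-yl)octa-2,6-dien-1-yl]oxy}-7-(triisopropylsilyloxy)coumarin | O=c1cc(OC/C=C(C)/CC/C=C(\C)Cc2cc(C)co2)c2ccc(O[Si](C(C)C)(C(C)C)C(C)C)cc2o1
F2 | step 8 | rac-3-[(6E)-3,7-dimethyl-8-(4-methylfuran-2-yl)octa-1,6-dien-3-yl]-4-hydroxy-7-(triisopropylsilyloxy)coumarin | C=CC(C)(CC/C=C(\C)Cc1cc(C)co1)c1c(O)c2ccc(O[Si](C(C)C)(C(C)C)C(C)C)cc2oc1=O
F3 | step 9 | dimethyl 2-[(3S,6E)-3,7-dimethyl-8-(4-methylfuran-2-yl)octa-1,6-dien-3-yl]propanedioate | C=C[C@](C)(CC/C=C(\C)Cc1cc(C)co1)C(C(=O)OC)C(=O)OC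
F4 | step 9 | methyl (3R,6E)-3-ethenyl-3,7-dimethyl-8-(4-methylfuran-2-yl)oct-6-enoate | C=C[C@](C)(CC/C=C(\C)Cc1cc(C)co1)CC(=O)OC
F5 | step 9 | (3R,6E)-3-ethenyl-N-methoxy-N,3,7-trimethyl-8-(4-methylfuran-2-yl)oct-6-enamide | C=C[C@](C)(CC/C=C(\C)Cc1cc(C)co1)CC(=O)N(C)OC
F6 | step 9 | 1-bromo-2,4-bis(tert-butyldimethylsilyloxy)benzene | Brc1ccc(O[Si](C)(C)C(C)(C)C)cc1O[Si](C)(C)C(C)(C)C
F7 | step 9 | [2,4-bis(tert-butyldimethylsilyloxy)phenyl]magnesium bromide | Br[Mg]c1ccc(O[Si](C)(C)C(C)(C)C)cc1O[Si](C)(C)C(C)(C)C
F8 | step 9 | (3R,6E)-1-[2,4-bis(tert-butyldimethylsilyloxy)phenyl]-3-ethenyl-3,7-dimethyl-8-(4-methylfuran-2-yl)oct-6-en-1-one | C=C[C@](C)(CC/C=C(\C)Cc1cc(C)co1)CC(=O)c1ccc(O[Si](C)(C)C(C)(C)C)cc1O[Si](C)(C)C(C)(C)C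
F9 | step 4 | (4-methylfuran-2-yl)lithium | [Li]c1cc(C)co1
F10 | step 4 | chlorido(4-methylfuran-2-yl)zinc | Cl[Zn]c1cc(C)co1
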